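**Retrosynthetic overview**

1. Target 19 is cut at the two outer CH2 bridges into the B–C–D nonaphenol 14 and two molecules of Mannich base 16 of butyrylfilicinic acid 15. These bonds are made last, at the single free ring carbon of ring B and of ring D.
2. Trimer 14 comes from its nona-O-benzyl ether 13. This is cut at the two bonds between ring C and the inner methylenes into ring C diiodide 5 and two molecules of benzylic zinc chloride 11 (two-directional Negishi coupling).
3. Both 5 and 11 derive from the tribenzyl ether 3 of butyrylphloroglucinol 1. The end-ring unit 15 is made from 1 by geminal C-methylation.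
4. Feature on which the plan rests: ring C is hexasubstituted, and its C3 and C5 (the two ring carbons bearing neither oxygen nor the butanoyl group) are the carbons bonded to the two inner methylenes. In 3 they are the only C–H positions of the phloroglucinol ring, so diiodination places the leaving groups exactly there.
5. No ring is formed. All five six-membered rings are carried in from 1 and are linked in the order C to B and D, then A and E.

Key step: step 7

Remark on the chemistry: the target has no stereocentre and no stereogenic double bond. The end rings are written in the enol form of the target SMILES, and that tautomer is assumed to be the one obtained.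

**Route**

Step 1
Reactants: 1, 1-(2,4,6-trihydroxyphenyl)butan-1-one (butyrylphloroglucinol); 2, benzyl bromide (3.6 equiv, three molecules incorporated)
Product: 3 1-[2,4,6-tris(benzyloxy)phenyl]butan-1-one
Conditions: BnBr (3.6 equiv), K2CO3 (4 equiv), DMF, 60 °C
Reagents that add atoms: benzyl bromide (2), BrCc1ccccc1
Why: Williamson ether synthesis; K2CO3 in a dipolar aprotic solvent favours O- over C-alkylation of the phenoxides, and excess bromide with mild heating should also alkylate the two hydroxyls chelated to the ketone.

Step 2
Reactants: 3, 1-[2,4,6-tris(benzyloxy)phenyl]butan-1-one (first portion); 4, N-iodosuccinimide (2.4 equiv, two molecules deliver iodine)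
Product: 5 1-[2,4,6-tris(benzyloxy)-3,5-diiodophenyl]butan-1-one
Conditions: NIS (2.4 equiv), CF3CO2H (0.3 equiv), MeCN, 0 °C to rt, dark
Reagents that add atoms: N-iodosuccinimide (4), O=C1CCC(=O)N1I
Why: Electrophilic aromatic iodination; the only two C–H positions of the trialkoxy ring are each flanked by two benzyloxy groups and should both react with acid-activated NIS, since the twisted ketone deactivates the ring only weakly and the benzyl phenyl rings are far less nucleophilic.

Step 3
Reactants: 3, 1-[2,4,6-tris(benzyloxy)phenyl]butan-1-one (second portion)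
Product: 7 2,4,6-tris(benzyloxy)-3-butanoylbenzaldehyde, via aryl iminium chloride 6 (not isolated)
Conditions: POCl3 (1.5 equiv), DMF, 0 to 45 °C; then H2O, 0 °C to rt
Reagents that add atoms: N,N-dimethylformamide, CN(C)C=O (formyl carbon); phosphoryl chloride, O=P(Cl)(Cl)Cl (chloride counter-ion of 6); water, O (aldehyde oxygen)
Why: Vilsmeier–Haack formylation; the chloroiminium ion attacks a ring carbon flanked by two benzyloxy groups, the iminium substituent of 6 then deactivates the ring against a second formylation, and the moderate temperature should keep the hindered ketone from reacting through its enol.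

Step 4
Reactants: 7, 2,4,6-tris(benzyloxy)-3-butanoylbenzaldehyde
Product: 8 1-[2,4,6-tris(benzyloxy)-3-(hydroxymethyl)phenyl]butan-1-one
Conditions: NaBH4 (0.5 equiv), THF/MeOH 4:1, −20 °C
Reagents that add atoms: none
Why: Chemoselective borohydride reduction; at low temperature the aldehyde should be reduced far faster than the di-ortho-substituted, out-of-plane aryl ketone.

Step 5
Reactants: 8, 1-[2,4,6-tris(benzyloxy)-3-(hydroxymethyl)phenyl]butan-1-one
Product: 10 1-[2,4,6-tris(benzyloxy)-3-(chloromethyl)phenyl]butan-1-one, via benzylic mesylate 9 (not isolated)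
Conditions: MsCl (1.2 equiv), 2,4,6-collidine (1.5 equiv), LiCl (3 equiv), DMF, 0 °C; cold aqueous work-up, used at once
Reagents that add atoms: lithium chloride, [Li+].[Cl-] (chlorine of 10); methanesulfonyl chloride, CS(=O)(=O)Cl (mesyl group of 9, its chloride joins the chloride pool)
Why: Mesylation followed by chloride displacement under Meyers-type conditions; the cold, non-acidic medium should give the electron-rich benzylic chloride without the acid that would promote Friedel–Crafts self-alkylation at the free ring position.

Step 6
Reactants: 10, 1-[2,4,6-tris(benzyloxy)-3-(chloromethyl)phenyl]butan-1-one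
Product: 11 [2,4,6-tris(benzyloxy)-3-butanoylbenzyl]zinc chloride (LiCl complex, THF solution)
Conditions: Zn dust (2 equiv, activated with BrCH2CH2Br and Me3SiCl), LiCl (1.5 equiv), THF, 25 °C; titrated with I2, used as solution
Reagents that add atoms: zinc, [Zn]
Why: LiCl-mediated direct insertion of zinc into a benzylic chloride; LiCl takes the organozinc off the metal surface, which should keep Wurtz homocoupling low, and a benzylic zinc chloride does not add to the hindered aryl ketone.

Step 7
Reactants: 5, 1-[2,4,6-tris(benzyloxy)-3,5-diiodophenyl]butan-1-one (1 equiv); 11, [2,4,6-tris(benzyloxy)-3-butanoylbenzyl]zinc chloride (2.6 equiv, two molecules incorporated, one at each iodide)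
Product: 13 nona-O-benzyl B–C–D trimer, via mono-coupled iodide 12 (not isolated)
Conditions: Pd(OAc)2 (5 mol %), SPhos (10 mol %), THF, 25 to 50 °C; 11 (2.6 equiv) added over 2 h
Reagents that add atoms: [2,4,6-tris(benzyloxy)-3-butanoylbenzyl]zinc chloride (11, second molecule, which converts 12 into 13), CCCC(=O)c1c(OCc2ccccc2)cc(OCc2ccccc2)c(C[Zn]Cl)c1OCc1ccccc1
Why: Twofold Negishi cross-coupling: the organozinc reduces divalent Pd(OAc)2 to SPhos-ligated zerovalent palladium, which inserts into a C–I bond of 5, the benzyl group passes from zinc to palladium, and reductive elimination forms the aryl–CH2 bond of 12, after which the same cycle with a second molecule of 11 at the remaining iodide gives 13. The closest known reaction type is the Pd(OAc)2/SPhos coupling of LiCl-solubilised benzylic zinc chlorides with ortho-substituted aryl halides. No ring is closed and no stereocentre is created. The step needs exhaustive coupling at two iodides that each sit between two benzyloxy groups, without homocoupling of the zinc reagent or proto-deiodination; the bulky, electron-rich SPhos ligand is suited to di-ortho-substituted partners, the new benzyl group of 12 is meta to the remaining iodide and so adds little hindrance, and slow addition keeps the stationary zinc concentration low. The positions of the new bonds are dictated by where iodine and zinc sit, the organozinc tolerates the hindered aryl ketones, and no cationic benzylic species is present that could attack the free C–H of rings B and D.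

Step 8
Reactants: 13, nona-O-benzyl B–C–D trimer
Product: 14 1-{3,5-bis[(3-butanoyl-2,4,6-trihydroxyphenyl)methyl]-2,4,6-trihydroxyphenyl}butan-1-one (B–C–D nonaphenol)
Conditions: H2 (1 atm), Pd/C (10 % Pd), EtOAc/MeOH 1:1, rt, degassed solvents
Reagents that add atoms: none
Why: Catalytic hydrogenolysis of benzyl ethers; all nine O–benzyl bonds should be cleaved, while the diarylmethane C–C bonds and the ortho-hydroxyaryl ketones are inert at atmospheric pressure and room temperature.

Step 9
Reactants: 1, 1-(2,4,6-trihydroxyphenyl)butan-1-one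
Product: 15 2-butanoyl-3,5-dihydroxy-6,6-dimethylcyclohexa-2,4-dien-1-one (butyrylfilicinic acid)
Conditions: NaOMe (3 equiv), MeI (2.2 equiv), MeOH, 0 °C to rt; extraction into aqueous NaHCO3, then chromatography
Reagents that add atoms: iodomethane, CI
Why: Base-mediated dearomatising C-methylation of an acylphloroglucinol; the phenoxide is alkylated twice on the same ring carbon, and the resulting enolised triketone should be separable from mono- and trimethylated companions through its higher acidity.

Step 10
Reactants: 15, butyrylfilicinic acid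
Product: 16 2-butanoyl-4-[(dimethylamino)methyl]-3,5-dihydroxy-6,6-dimethylcyclohexa-2,4-dien-1-one (Mannich base, betaine)
Conditions: CH2O (37 % aq, 1.1 equiv), Me2NH (40 % aq, 1.5 equiv), premixed in EtOH, 0 °C; 15 added slowly, 0 °C to rt
Reagents that add atoms: formaldehyde, C=O; dimethylamine, CNC
Why: Mannich reaction; the single ring C–H between the two enol carbons adds to the iminium ion, and slow addition to excess amine, with the betaine expected to precipitate, keeps 16 away from unreacted 15 and so from methylene-bis dimer formation.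

Step 11
Reactants: 14, B–C–D nonaphenol (1 equiv); 16, Mannich base of butyrylfilicinic acid (2.4 equiv, two molecules incorporated, one at ring B and one at ring D)
Product: 19 pentaalbaspidin BBBBB, via methylene trione 17 (not isolated), via ABCD tetramer 18 (not isolated)
Conditions: AcOH (5 equiv), degassed 1,4-dioxane, 60 °C, Ar; dilute HCl work-up
Reagents that add atoms: Mannich base 16 (second molecule, which converts 18 into 19), CCCC(=O)C1=C(O)C(CN(C)C)=C(O)C(C)(C)C1=O
Why: Mannich-base alkylation by elimination and conjugate addition; loss of dimethylamine from 16 gives the 2-methylene trione 17, which is attacked by the one free ring carbon of ring B and then of ring D in a Friedel–Crafts-type Michael addition with re-aromatisation, while ring C has no free position and the acetic acid buffer should suppress base-induced bridge exchange.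

**Compound list**

1 | 1-(2,4,6-trihydroxyphenyl)butan-1-one (butyrylphloroglucinol) | CCCC(=O)c1c(O)cc(O)cc1O | starting material
2 | benzyl bromide | BrCc1ccccc1 | starting material
3 | 1-[2,4,6-tris(benzyloxy)phenyl]butan-1-one | CCCC(=O)c1c(OCc2ccccc2)cc(OCc2ccccc2)cc1OCc1ccccc1 | intermediate
4 | N-iodosuccinimide | O=C1CCC(=O)N1I | starting material
5 | 1-[2,4,6-tris(benzyloxy)-3,5-diiodophenyl]butan-1-one | CCCC(=O)c1c(OCc2ccccc2)c(I)c(OCc2ccccc2)c(I)c1OCc1ccccc1 | intermediate
6 | N-{[2,4,6-tris(benzyloxy)-3-butanoylphenyl]methylidene}-N-methylmethanaminium chloride | CCCC(=O)c1c(OCc2ccccc2)cc(OCc2ccccc2)c(C=[N+](C)C)c1OCc1ccccc1.[Cl-] | intermediate (not isolated)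
7 | 2,4,6-tris(benzyloxy)-3-butanoylbenzaldehyde | CCCC(=O)c1c(OCc2ccccc2)cc(OCc2ccccc2)c(C=O)c1OCc1ccccc1 | intermediate
8 | 1-[2,4,6-tris(benzyloxy)-3-(hydroxymethyl)phenyl]butan-1-one | CCCC(=O)c1c(OCc2ccccc2)cc(OCc2ccccc2)c(CO)c1OCc1ccccc1 | intermediate
9 | [2,4,6-tris(benzyloxy)-3-butanoylphenyl]methyl methanesulfonate | CCCC(=O)c1c(OCc2ccccc2)cc(OCc2ccccc2)c(COS(C)(=O)=O)c1OCc1ccccc1 | intermediate (not isolated)
10 | 1-[2,4,6-tris(benzyloxy)-3-(chloromethyl)phenyl]butan-1-one | CCCC(=O)c1c(OCc2ccccc2)cc(OCc2ccccc2)c(CCl)c1OCc1ccccc1 | intermediate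
11 | [2,4,6-tris(benzyloxy)-3-butanoylbenzyl]zinc chloride | CCCC(=O)c1c(OCc2ccccc2)cc(OCc2ccccc2)c(C[Zn]Cl)c1OCc1ccccc1 | intermediate
12 | 1-{2,4,6-tris(benzyloxy)-3-iodo-5-{[2,4,6-tris(benzyloxy)-3-butanoylphenyl]methyl}phenyl}butan-1-one | CCCC(=O)c1c(OCc2ccccc2)cc(OCc2ccccc2)c(Cc2c(OCc3ccccc3)c(I)c(OCc3ccccc3)c(C(=O)CCC)c2OCc2ccccc2)c1OCc1ccccc1 | intermediate (not isolated)
13 | 1-{2,4,6-tris(benzyloxy)-3,5-bis{[2,4,6-tris(benzyloxy)-3-butanoylphenyl]methyl}phenyl}butan-1-one (nona-O-benzyl B–C–D trimer) | CCCC(=O)c1c(OCc2ccccc2)cc(OCc2ccccc2)c(Cc2c(OCc3ccccc3)c(Cc3c(OCc4ccccc4)cc(OCc4ccccc4)c(C(=O)CCC)c3OCc3ccccc3)c(OCc3ccccc3)c(C(=O)CCC)c2OCc2ccccc2)c1OCc1ccccc1 | intermediate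
14 | 1-{3,5-bis[(3-butanoyl-2,4,6-trihydroxyphenyl)methyl]-2,4,6-trihydroxyphenyl}butan-1-one (B–C–D nonaphenol) | CCCC(=O)c1c(O)cc(O)c(Cc2c(O)c(Cc3c(O)cc(O)c(C(=O)CCC)c3O)c(O)c(C(=O)CCC)c2O)c1O | intermediate
15 | 2-butanoyl-3,5-dihydroxy-6,6-dimethylcyclohexa-2,4-dien-1-one (butyrylfilicinic acid) | CCCC(=O)C1=C(O)C=C(O)C(C)(C)C1=O | intermediate
16 | 2-butanoyl-4-[(dimethylamino)methyl]-3,5-dihydroxy-6,6-dimethylcyclohexa-2,4-dien-1-one | CCCC(=O)C1=C(O)C(CN(C)C)=C(O)C(C)(C)C1=O | intermediate
17 | 2-butanoyl-3-hydroxy-6,6-dimethyl-4-methylidenecyclohex-2-ene-1,5-dione | CCCC(=O)C1=C(O)C(=C)C(=O)C(C)(C)C1=O | intermediate (not isolated)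
18 | ABCD tetramer (ring A joined to ring B of 14, ring D still carrying its free C–H) | CCCC(=O)C1=C(O)C(Cc2c(O)c(Cc3c(O)c(Cc4c(O)cc(O)c(C(=O)CCC)c4O)c(O)c(C(=O)CCC)c3O)c(O)c(C(=O)CCC)c2O)=C(O)C(C)(C)C1=O | intermediate (not isolated)
19 | pentaalbaspidin BBBBB | CCCC(=O)C1=C(O)C(Cc2c(O)c(Cc3c(O)c(Cc4c(O)c(CC5=C(O)C(C)(C)C(=O)C(C(=O)CCC)=C5O)c(O)c(C(=O)CCC)c4O)c(O)c(C(=O)CCC)c3O)c(O)c(C(=O)CCC)c2O)=C(O)C(C)(C)C1=O | target

**Step count**

Total: 11 steps. Longest linear sequence: 8 steps (steps 1, 3, 4, 5, 6, 7, 8 and 11).

**Steps most likely to fail**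

Step 7. The second coupling may stall at the hindered mono-iodide, with proto-deiodination of the aryl–palladium species and Wurtz-type homocoupling of the zinc reagent consuming the partners. The fallback sets out from chloride 10 and diiodide 5 and replaces the zinc nucleophile by a boron one. Palladium-catalysed borylation of 10 (B2pin2, Pd(dba)2, tris(4-methoxyphenyl)phosphine, KOAc, toluene, 50 °C) should give 1-{2,4,6-tris(benzyloxy)-3-[(4,4,5,5-tetramethyl-1,3,2-dioxaborolan-2-yl)methyl]phenyl}butan-1-one F1, a storable benzylic boronate. A twofold Suzuki–Miyaura coupling of F1 (2.6 equiv, two molecules incorporated) with 5 (PdCl2(dppf), K3PO4, toluene/H2O, 80 °C) then returns to the route at 13.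

Step 11. Under the conditions that release the amine, the methylene bridges may exchange by retro-Michael fragmentation. The methylene trione may also be captured by triketone liberated through retro-Mannich cleavage instead of by the trimer, so that the double coupling stays incomplete. The fallback sets out from 14 and 15 and inverts the roles of the partners. Mannich reaction of 14 with formaldehyde and dimethylamine in EtOH should give 1-{3,5-bis({3-butanoyl-5-[(dimethylamino)methyl]-2,4,6-trihydroxyphenyl}methyl)-2,4,6-trihydroxyphenyl}butan-1-one F2, in which both free ring carbons carry the aminomethyl group. Heating F2 with an excess of 15 (4 equiv, two molecules incorporated) in dioxane at 80–90 °C should expel dimethylamine and let the enol carbon of 15 add to the resulting ortho-quinone methides. No electrophile derived from the triketone is present, so it cannot dimerise. The sequence comes back at target 19.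

Step 5. The benzylic chloride may ionise during formation or handling and alkylate the free ring position of a second molecule, giving oligomers. The fallback sets out from alcohol 8 and avoids an isolated benzylic halide. Phosphorylation (ClP(O)(OEt)2, pyridine, DMAP, CH2Cl2, 0 °C) should give [2,4,6-tris(benzyloxy)-3-butanoylphenyl]methyl diethyl phosphate F3, which can be purified and stored. Treatment with Zn dust and LiI (1.1 equiv) in N,N-dimethylacetamide/THF at 40 °C should pass through 1-[2,4,6-tris(benzyloxy)-3-(iodomethyl)phenyl]butan-1-one F4, present only at low concentration and consumed at the metal, to [2,4,6-tris(benzyloxy)-3-butanoylbenzyl]zinc iodide F5. F5 (2.6 equiv, two molecules incorporated) is coupled with 5 under the conditions of step 7, and the sequence comes back at 13.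

**Further compounds**

F1 | step 7 | 1-{2,4,6-tris(benzyloxy)-3-[(4,4,5,5-tetramethyl-1,3,2-dioxaborolan-2-yl)methyl]phenyl}butan-1-one | CCCC(=O)c1c(OCc2ccccc2)cc(OCc2ccccc2)c(CB2OC(C)(C)C(C)(C)O2)c1OCc1ccccc1
F2 | step 11 | 1-{3,5-bis({3-butanoyl-5-[(dimethylamino)methyl]-2,4,6-trihydroxyphenyl}methyl)-2,4,6-trihydroxyphenyl}butan-1-one | CCCC(=O)c1c(O)c(CN(C)C)c(O)c(Cc2c(O)c(Cc3c(O)c(CN(C)C)c(O)c(C(=O)CCC)c3O)c(O)c(C(=O)CCC)c2O)c1O
F3 | step 5 | [2,4,6-tris(benzyloxy)-3-butanoylphenyl]methyl diethyl phosphate | CCCC(=O)c1c(OCc2ccccc2)cc(OCc2ccccc2)c(COP(=O)(OCC)OCC)c1OCc1ccccc1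
F4 | step 5 | 1-[2,4,6-tris(benzyloxy)-3-(iodomethyl)phenyl]butan-1-one | CCCC(=O)c1c(OCc2ccccc2)cc(OCc2ccccc2)c(CI)c1OCc1ccccc1
F5 | step 5 | [2,4,6-tris(benzyloxy)-3-butanoylbenzyl]zinc iodide | CCCC(=O)c1c(OCc2ccccc2)cc(OCc2ccccc2)c(C[Zn]I)c1OCc1ccccc1
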